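Ring B is taken apart into three pieces: a terminal alkyne, one carbonyl ligand and a dialkoxyvinyl methoxycarbene of zerovalent chromium. The benzannulation exploits the oxygen pattern of ring B: para oxygens at C2' and C5', a single C6'–H and the chromone on C1'. In one operation it forms C5'–C6', C1'–C2' and C2'–C3', closes ring B on a finished ring A/C chromone, and delivers every oxygen already differentiated: C5'-OMe from the carbene carbon, C4'-OMe and C3'-OBn from the vinyl group, and the only free phenol, C2'-OH, from CO. The precursors are a 5-O-benzyl-2-ethynylchromone and a (Z)-2-benzyloxy-1-methoxyvinyl methoxycarbene complex; methylation and one hydrogenolysis finish.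

Key step: step 9

Remark: the enol-ether double bond of the carbene side chain is taken as (Z) (benzyloxy trans to the carbene carbon, hydrogen turned toward it); this geometry is erased when ring B aromatizes, so a minor (E) isomer should not change the constitution of the product.

Step 1
Reactants: 1 methyl methoxyacetate
Product: 3 methyl (Z)-3-(benzyloxy)-2-methoxyprop-2-enoate, via sodium formyl enolate 2 (not isolated)
Conditions: HCO2Me, NaH, THF, 0 °C to rt; evaporate; BnBr, DMF, 0 °C to rt
Reagents that add atoms: methyl formate, COC=O; benzyl bromide, BrCc1ccccc1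
Why: Crossed Claisen formylation gives the delocalized sodium formyl enolate, and O-alkylation of such α-substituted formyl ester enolates in a dipolar aprotic solvent (the route used for β-alkoxyacrylates) should give the enol ether with the benzyloxy group trans to the ester, that is (Z); no stereocentre is formed.

Step 2
Reactants: 3 methyl (Z)-3-(benzyloxy)-2-methoxyprop-2-enoate
Product: 4 (Z)-3-(benzyloxy)-2-methoxyprop-2-enoic acid
Conditions: LiOH, THF/H2O, rt; then 1 M HCl to pH 3, 0 °C
Reagents that add atoms: lithium hydroxide, [Li+].[OH-]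
Why: Saponification of the methyl ester; the push-pull β-alkoxyacrylate resists hydroxide addition and the enol ether survives brief cold acidification, as for simple 3-alkoxyacrylic acids.

Step 3
Reactants: 4 (Z)-3-(benzyloxy)-2-methoxyprop-2-enoic acid; 5 chromium hexacarbonyl, Cr(CO)6
Product: 9 pentacarbonyl[(Z)-3-(benzyloxy)-1,2-dimethoxyprop-2-en-1-ylidene]chromium, via acid chloride 6 (not isolated), via K2Cr(CO)5 7 (not isolated), via potassium acyl chromate 8 (not isolated)
Conditions: (COCl)2, cat. DMF, CH2Cl2, 0 °C to rt, evaporate; add to K2Cr(CO)5 [from 5, KC8, THF, −78 to 0 °C] at −78 °C, then 0 °C; evaporate; Me3OBF4, CH2Cl2, 0 °C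
Reagents that add atoms: trimethyloxonium tetrafluoroborate, C[O+](C)C.F[B-](F)(F)F
Why: Acyl chromate route to Fischer carbenes: KC8 reduces Cr(CO)6 to the nucleophilic dianion, which is acylated at chromium by the acid chloride, and the hard oxonium salt then methylates the acyl oxygen, so no vinyllithium with two different enol ether oxygens has to be made.

Step 4
Reactants: 10 2',6'-dihydroxy-4'-methoxyacetophenone; 11 diethyl oxalate
Product: 13 ethyl 5-hydroxy-7-methoxy-4-oxo-4H-chromene-2-carboxylate, via diketo ester 12 (not isolated)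
Conditions: NaOEt, EtOH, reflux; then conc. HCl, EtOH, reflux
Reagents that add atoms: none
Why: Claisen condensation of the acetophenone enolate with the oxalate followed by acid-catalysed cyclodehydration (oxalate chromone synthesis); the two phenols are equivalent, so ring closure can give only one chromone.

Step 5
Reactants: 13 ethyl 5-hydroxy-7-methoxy-4-oxo-4H-chromene-2-carboxylate
Product: 14 ethyl 5-(benzyloxy)-7-methoxy-4-oxo-4H-chromene-2-carboxylate
Conditions: BnBr, K2CO3, DMF, 60 °C
Reagents that add atoms: benzyl bromide, BrCc1ccccc1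
Why: Williamson etherification of the single, hydrogen-bonded 5-OH, which needs warm DMF but has no competitor; benzyl is chosen so that one hydrogenolysis later frees both phenols.

Step 6
Reactants: 14 ethyl 5-(benzyloxy)-7-methoxy-4-oxo-4H-chromene-2-carboxylate
Product: 15 5-(benzyloxy)-2-(hydroxymethyl)-7-methoxy-4H-chromen-4-one
Conditions: NaBH4, MeOH/THF, 0 °C
Reagents that add atoms: none
Why: Chemoselective borohydride reduction: the 2-carboxylate is an electron-poor ester activated by the pyranone ring and is reduced at 0 °C, while the vinylogous-ester carbonyl at C4 reacts far more slowly.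

Step 7
Reactants: 15 5-(benzyloxy)-2-(hydroxymethyl)-7-methoxy-4H-chromen-4-one
Product: 16 5-(benzyloxy)-7-methoxy-4-oxo-4H-chromene-2-carbaldehyde
Conditions: Dess–Martin periodinane, NaHCO3, CH2Cl2, 0 °C to rt
Reagents that add atoms: none
Why: Dess–Martin oxidation of the primary allylic-type alcohol under buffered, non-aqueous conditions stops at the aldehyde and leaves the benzyl ether and pyranone alone.

Step 8
Reactants: 16 5-(benzyloxy)-7-methoxy-4-oxo-4H-chromene-2-carbaldehyde
Product: 17 5-(benzyloxy)-2-ethynyl-7-methoxy-4H-chromen-4-one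
Conditions: Me3SiCHN2, LiN(i-Pr)2, THF, −78 °C; add 16, −78 °C to rt; aq. NH4Cl
Reagents that add atoms: trimethylsilyldiazomethane, C[Si](C)(C)C=[N+]=[N-]
Why: Colvin rearrangement: lithiated trimethylsilyldiazomethane adds to the non-enolizable aldehyde, Peterson-type loss of Me3SiOLi gives a diazoalkene, and loss of N2 with a 1,2-hydrogen shift of the alkylidene carbene gives the terminal alkyne; the aprotic, cold conditions keep alkoxide and alcohol away from the two conjugate acceptors.

Step 9
Reactants: 9 pentacarbonyl[(Z)-3-(benzyloxy)-1,2-dimethoxyprop-2-en-1-ylidene]chromium; 17 5-(benzyloxy)-2-ethynyl-7-methoxy-4H-chromen-4-one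
Product: 19 5,3'-bis(benzyloxy)-2'-hydroxy-7,4',5'-trimethoxyflavone, via ring B Cr(CO)3 complex 18 (not isolated)
Conditions: 9 (1.3 equiv), 17 added slowly, THF (degassed, 0.05 M), 50 °C, Ar; then air, EtOAc, rt
Reagents that add atoms: none
Why: Thermal loss of one cis CO from 9 opens a site for 17, which inserts into the Cr=C bond with its CH terminus on the former carbene carbon (C5'–C6'); CO insertion into the resulting vinylcarbene forms C1'–C2' and an η4-dienylketene. Ring B then closes by a thermal six-electron (disrotatory) electrocyclization between the ketene carbon and the vinyl β-carbon (C2'–C3'), and enolization of the cyclohexadienone gives the phenol as its Cr(CO)3 complex 18, which air strips to 19. The closest known reaction type is the Dötz benzannulation of alkenyl(methoxy)carbene complexes of zerovalent chromium with terminal alkynes, including aryl- and carbonyl-conjugated ones. No stereocentre is created. The step needs regioselective insertion, secured by the terminal alkyne (large chromonyl group next to the CO-derived carbon, hydrogen next to C5'), and phenol rather than five-ring formation, favoured by chromium, by the alkenyl (not aryl) carbene and by THF; the inward hydrogen on the (Z)-configured β-carbon keeps the ring closure unhindered.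

Step 10
Reactants: 19 5,3'-bis(benzyloxy)-2'-hydroxy-7,4',5'-trimethoxyflavone
Product: 20 5,3'-bis(benzyloxy)-7,2',4',5'-tetramethoxyflavone
Conditions: MeI, K2CO3, DMF, 40 °C
Reagents that add atoms: methyl iodide, CI
Why: Williamson methylation of the only free phenol, which is flanked on both sides and therefore given excess MeI in DMF; all other oxygens are already capped.

Step 11
Reactants: 20 5,3'-bis(benzyloxy)-7,2',4',5'-tetramethoxyflavone
Product: 21 5,3'-dihydroxy-7,2',4',5'-tetramethoxyflavone
Conditions: H2 (1 atm), 10% Pd/C, EtOAc/MeOH, rt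
Reagents that add atoms: none
Why: Hydrogenolysis of both benzyl aryl ethers on Pd/C at atmospheric pressure, conditions under which the flavone C2–C3 double bond and the methyl ethers are normally retained.

Compound list
1 | methyl methoxyacetate | COCC(=O)OC | starting material
2 | sodium enolate of methyl 2-methoxy-3-oxopropanoate (formed in situ, geometry not fixed) | COC(=O)C(OC)=C[O-].[Na+] | intermediate
3 | methyl (Z)-3-(benzyloxy)-2-methoxyprop-2-enoate | COC(=O)/C(OC)=C/OCc1ccccc1 | intermediate
4 | (Z)-3-(benzyloxy)-2-methoxyprop-2-enoic acid | OC(=O)/C(OC)=C/OCc1ccccc1 | intermediate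
5 | chromium hexacarbonyl, Cr(CO)6 | O=C=[Cr](=C=O)(=C=O)(=C=O)(=C=O)=C=O | starting material
6 | (Z)-3-(benzyloxy)-2-methoxyprop-2-enoyl chloride (formed in situ) | ClC(=O)/C(OC)=C/OCc1ccccc1 | intermediate
7 | dipotassium pentacarbonylchromate, K2Cr(CO)5 (formed in situ) | [K+].[K+].O=C=[Cr-2](=C=O)(=C=O)(=C=O)=C=O | intermediate
8 | potassium pentacarbonyl[(Z)-3-(benzyloxy)-2-methoxyprop-2-enoyl]chromate (formed in situ) | [K+].O=C([Cr-](=C=O)(=C=O)(=C=O)(=C=O)=C=O)/C(OC)=C/OCc1ccccc1 | intermediate
9 | pentacarbonyl[(Z)-3-(benzyloxy)-1,2-dimethoxyprop-2-en-1-ylidene]chromium | COC(=[Cr](=C=O)(=C=O)(=C=O)(=C=O)=C=O)/C(OC)=C/OCc1ccccc1 | intermediate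
10 | 2',6'-dihydroxy-4'-methoxyacetophenone | CC(=O)c1c(O)cc(OC)cc1O | starting material
11 | diethyl oxalate | CCOC(=O)C(=O)OCC | starting material
12 | ethyl 4-(2,6-dihydroxy-4-methoxyphenyl)-2,4-dioxobutanoate (formed in situ) | CCOC(=O)C(=O)CC(=O)c1c(O)cc(OC)cc1O | intermediate
13 | ethyl 5-hydroxy-7-methoxy-4-oxo-4H-chromene-2-carboxylate | CCOC(=O)c1cc(=O)c2c(O)cc(OC)cc2o1 | intermediate
14 | ethyl 5-(benzyloxy)-7-methoxy-4-oxo-4H-chromene-2-carboxylate | CCOC(=O)c1cc(=O)c2c(OCc3ccccc3)cc(OC)cc2o1 | intermediate
15 | 5-(benzyloxy)-2-(hydroxymethyl)-7-methoxy-4H-chromen-4-one | OCc1cc(=O)c2c(OCc3ccccc3)cc(OC)cc2o1 | intermediate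
16 | 5-(benzyloxy)-7-methoxy-4-oxo-4H-chromene-2-carbaldehyde | O=Cc1cc(=O)c2c(OCc3ccccc3)cc(OC)cc2o1 | intermediate
17 | 5-(benzyloxy)-2-ethynyl-7-methoxy-4H-chromen-4-one | C#Cc1cc(=O)c2c(OCc3ccccc3)cc(OC)cc2o1 | intermediate
18 | tricarbonylchromium η6 complex of 19 on ring B (formed in situ; written as two dot-joined parts) | COc1cc(OCc2ccccc2)c2c(=O)cc(-c3cc(OC)c(OC)c(OCc4ccccc4)c3O)oc2c1.O=C=[Cr](=C=O)=C=O | intermediate
19 | 5,3'-bis(benzyloxy)-2'-hydroxy-7,4',5'-trimethoxyflavone | COc1cc(OCc2ccccc2)c2c(=O)cc(-c3cc(OC)c(OC)c(OCc4ccccc4)c3O)oc2c1 | intermediate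
20 | 5,3'-bis(benzyloxy)-7,2',4',5'-tetramethoxyflavone | COc1cc(OCc2ccccc2)c2c(=O)cc(-c3cc(OC)c(OC)c(OCc4ccccc4)c3OC)oc2c1 | intermediate
21 | 5,3'-dihydroxy-7,2',4',5'-tetramethoxyflavone | COc1cc(O)c2c(=O)cc(-c3cc(OC)c(OC)c(O)c3OC)oc2c1 | target

Total steps: 11
Longest linear sequence: 8 steps (steps 4 to 11, from 10); the carbene arm (steps 1 to 3) joins at step 9.

Steps most likely to fail

1. Step 9. The donor-rich carbene may shed CO slowly. After alkyne insertion the vinylcarbene may cyclize without taking up CO or add a second alkyne, and the electron-poor alkyne may oligomerize at the metal, so conversion to the phenol could be low. The fallback abandons the benzannulation for a classical flavone synthesis, sets out from 10 and comes back at 20, ahead of step 11.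
   - Mono-benzylation of 10 (BnBr, K2CO3, acetone, reflux) should give 2'-benzyloxy-6'-hydroxy-4'-methoxyacetophenone F1, the second phenol being held by the hydrogen bond to the ketone.
   - Ring B would be made from commercial 2,6-dimethoxyphenol: O-benzylation (BnBr, K2CO3, DMF) to 2-benzyloxy-1,3-dimethoxybenzene F2, then Vilsmeier–Haack formylation (POCl3, DMF, 80 °C) para to a methoxy group to 3-benzyloxy-2,4-dimethoxybenzaldehyde F3.
   - Bromination (NBS, MeCN) at the one position activated by both methoxy groups should give 3-benzyloxy-5-bromo-2,4-dimethoxybenzaldehyde F4, and copper-mediated methoxylation (NaOMe, CuBr, DMF/MeOH, 110 °C) 3-benzyloxy-2,4,5-trimethoxybenzaldehyde F5.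
   - Claisen–Schmidt condensation of F1 with F5 (KOH, EtOH, rt) would give (E)-1-(2-benzyloxy-6-hydroxy-4-methoxyphenyl)-3-(3-benzyloxy-2,4,5-trimethoxyphenyl)prop-2-en-1-one F6, and oxidative cyclization (cat. I2, DMSO, 120 °C) would close ring C to 20.

2. Step 8. The lithiated diazo reagent may add to the pyranone ring in competition with the aldehyde, or the alkylidene carbene may be intercepted before the hydrogen shift, which would erode the alkyne. The fallback replaces the carbene rearrangement by olefination and elimination, sets out from 16 and comes back at 17. Wittig bromomethylenation of 16 with the ylide from (bromomethyl)triphenylphosphonium bromide and KOt-Bu (THF, −78 °C) should give (Z)-5-(benzyloxy)-2-(2-bromovinyl)-7-methoxy-4H-chromen-4-one F7. Anti elimination of HBr with DBU (THF, rt), helped by the acidity of the vinylic hydrogen next to the chromone, would then give 17.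

3. Step 3. The potassium acyl chromate may be lost before or during O-methylation, through oxidation, protonation or decomposition in the crude mixture that still holds KCl and graphite, so that little carbene is formed. The fallback replaces direct alkylation by acylation and alcoholysis, sets out from 8 and comes back at 9.
   - Cation exchange of 8 with Me4NBr in water should precipitate tetramethylammonium pentacarbonyl[(Z)-3-(benzyloxy)-2-methoxyprop-2-enoyl]chromate F8, a storable salt that can be purified.
   - Acetyl bromide (CH2Cl2, −40 °C) would convert it into pentacarbonyl[(Z)-1-acetoxy-3-(benzyloxy)-2-methoxyprop-2-en-1-ylidene]chromium F9.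
   - Methanol (−40 °C to rt) would displace acetate by addition–elimination at the carbene carbon to give 9.

Further compounds
F1 | step 9 | 2'-benzyloxy-6'-hydroxy-4'-methoxyacetophenone | CC(=O)c1c(O)cc(OC)cc1OCc1ccccc1
F2 | step 9 | 2-benzyloxy-1,3-dimethoxybenzene | COc1cccc(OC)c1OCc1ccccc1
F3 | step 9 | 3-benzyloxy-2,4-dimethoxybenzaldehyde | COc1ccc(C=O)c(OC)c1OCc1ccccc1
F4 | step 9 | 3-benzyloxy-5-bromo-2,4-dimethoxybenzaldehyde | COc1c(Br)cc(C=O)c(OC)c1OCc1ccccc1
F5 | step 9 | 3-benzyloxy-2,4,5-trimethoxybenzaldehyde | COc1cc(C=O)c(OC)c(OCc2ccccc2)c1OC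
F6 | step 9 | (E)-1-(2-benzyloxy-6-hydroxy-4-methoxyphenyl)-3-(3-benzyloxy-2,4,5-trimethoxyphenyl)prop-2-en-1-one | COc1cc(O)c(C(=O)/C=C/c2cc(OC)c(OC)c(OCc3ccccc3)c2OC)c(OCc2ccccc2)c1
F7 | step 8 | (Z)-5-(benzyloxy)-2-(2-bromovinyl)-7-methoxy-4H-chromen-4-one | Br/C=C\c1cc(=O)c2c(OCc3ccccc3)cc(OC)cc2o1
F8 | step 3 | tetramethylammonium pentacarbonyl[(Z)-3-(benzyloxy)-2-methoxyprop-2-enoyl]chromate | C[N+](C)(C)C.O=C([Cr-](=C=O)(=C=O)(=C=O)(=C=O)=C=O)/C(OC)=C/OCc1ccccc1
F9 | step 3 | pentacarbonyl[(Z)-1-acetoxy-3-(benzyloxy)-2-methoxyprop-2-en-1-ylidene]chromium | CC(=O)OC(=[Cr](=C=O)(=C=O)(=C=O)(=C=O)=C=O)/C(OC)=C/OCc1ccccc1
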